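(The runs were generated by integration with constants of no real substance.)

Time is what my colleague and I dispute at this board: does target in this flask grow along a straight line, or does it slow as the run goes on?

| flask | substrate | gas | free catalyst | remark | time |
|---|---|---|---|---|---|
| Monday's | 1.1 M | 200 mM (held) | 11 mM | run made earlier |  |
| Tuesday's | 2.4 M | 200 mM (held) | 11 mM | run made earlier |  |
| flask | 1.6 M | 200 mM (held) | 11 mM |  | 25 min |

| run | time / min | target / % |
|---|---|---|
| Monday's | 1.50 | 4 |
| Monday's | 5.00 | 12 |
| Monday's | 8.00 | 25 |
| Monday's | 12.0 | 30 |
| Monday's | 20.0 | 42 |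
| Monday's | 25.0 | 48 |
| Monday's | 30.0 | 52 |
| Tuesday's | 2.50 | 6 |
| Tuesday's | 4.00 | 7 |
| Tuesday's | 6.00 | 11 |
| Tuesday's | 8.00 | 12 |
| Tuesday's | 12.0 | 21 |
| Tuesday's | 20.0 | 35 |
| Tuesday's | 30.0 | 46 |

(standard deviation of a reading: 1.5 percentage points)

- what was read earlier has a scatter of 1.5 percentage points, one standard deviation
- at the start none of the gas is in solution
- a reading or a percentage of target counts all its forms, free or not

* amount of target in percent of the substrate charged, at 80 s, 6.0 min and 25 min

My colleague draws the straight line, a fixed molar rate r for each charge (zero order in substrate). Monday's reading at 12.0 min gives 0.0275 M min⁻¹ and Tuesday's at the same time gives 0.0420 M min⁻¹. The flask's charge lies a share w = 0.385 of the way from Monday's charge to Tuesday's, so my colleague's estimate of r for the flask is 0.0331 M min⁻¹. That line reaches 2.76 %, 12.4 % and 51.7 % at the asked times.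

I work with what is left. I take the natural logarithm of the charge over the part of it not yet target and divide by the time, which gives a first-order constant k for that reading. Monday's last-but-one reading gives 0.0262 min⁻¹ and Tuesday's last gives 0.0205 min⁻¹, so k as read is smaller on Tuesday, and I do not use one value for both charges. The same share w gives the flask 0.0240 min⁻¹, its fraction-left constant, an apparent pseudo-first-order constant. The part not yet target then falls as exp(−kt), and my reckoning gives 3.15 %, 13.4 % and 45.1 %.

Against the line I hold up Monday's run: its own rate carried to 25.0 min gives 62.5 %, and the reading is 48 %. My colleague answers that at 6.0 min our two curves lie 1 percentage point apart, less than the scatter. At 25 min they part by 6.6 points.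

The forecast gives 3.2 %, 13 % and 46 %, on the ground “Absolute rate still rises, but less than proportionally”.

The flask gives 2.68 %, 13.7 % and 44.2 %, so at 25 min the line stands 7.5 points high and my curve 0.90 points high.

    substrate + free catalyst ⇌ catalyst intermediate A (K = 0.530 M⁻¹, k = 0.0640 M⁻¹ s⁻¹)
    coupling partner + catalyst intermediate A ⇌ catalyst intermediate B (K = 6.30 M⁻¹, k = 42.0 M⁻¹ s⁻¹)
    catalyst intermediate B → free catalyst + target (k = 11.0 s⁻¹)
    substrate + target ⇌ idle adduct, settled at all times (K = 2.50 M⁻¹)
    gas ⇌ coupling partner, rate k5*(csat - [coupling partner]) (kL = 0.00360 s⁻¹)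
    target → over-reaction product (k = 1.80 × 10⁻⁴ s⁻¹)

In this flask the line holds for the early part of the run: at 6.0 min it misses by 1.3 points, less than the scatter. At 25.0 min this flask holds substrate at 29.4 % and idle adduct at 47.8 %, counted as two, with its target inside the figure for target. Carried to 12.5 min, the fraction-left constant gives 25.9 %, and the flask holds 27.2 %.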